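## Structural features

The target is a guaiane: a five-membered ring (C1–C5) and a seven-membered ring (C1, C5, C6–C10) share the C1–C5 bond, with H1 and H5 on opposite faces (trans-fused hydroazulene). C4 and C10 carry methyl groups, C7 an isopropyl group and C8 a 4-hydroxybenzoyloxy group. There are seven stereocentres, (1R,3R,4S,5S,7S,8R,10R): C3–C4–C5–C1–C10 are contiguous and C7–C8 are adjacent. The epoxide oxygen, the 10-hydroxyl and the isopropyl group lie on the face of H1. The ester oxygen, C14 and C15 lie on the face of H5, so O8 is 1,3-anti to O10 and trans to the isopropyl group. The fragile groups are the trisubstituted epoxide (acid, with the 10-hydroxyl nearby), the phenolic ester (base), and the tertiary carbinol β to C8, which can undergo retro-aldol cleavage or elimination while C8 is a ketone. The real difficulty is to close the seven-membered ring while fixing the quaternary carbinol C10 and then relay its configuration to C8. Once the ketol exists no base equilibration is safe, because ring opening and five-membered aldol closures (C7 to C10, C1 to C8) compete, so C7 must already be correct. The key step reads C8–C9–C10 as an aldol retron: a C8 ketone, its α-carbon C9, and the carbonyl of an acetyl group on C1, the two arms being held trans on the cyclopentene.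

## Logic of the disconnections

**30 to 29.** The phenolic O–Si bond is cut. A free phenol would compete in the acylation and is best kept away from the peroxide step. Nothing is simplified structurally. The forward step must spare the epoxide and the aryl ester, which calls for buffered fluoride.

**29 to 28.** The C3–O and C4–O bonds of the epoxide are cut. The epoxide is the most acid-sensitive group and is therefore made last among the skeletal changes. Two stereocentres are traded for an alkene. The forward step must deliver oxygen to the face of H1, which the 10-hydroxyl on that face can direct.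

**28 to 23 and 26; 26 to 24.** The C8 O–acyl bond is cut, then the O–Si bond of the acid. This is convergent and removes the aromatic part. The forward acylation must choose the secondary C8 hydroxyl over the tertiary C10 hydroxyl and needs no inversion.

**23 to 22.** The C8–H bond is cut (carbinol to ketone). This exposes the β-hydroxy ketone. The forward reduction must give the 1,3-anti diol, which asks for hydride delivery from the C10 oxygen.

**22 to 19.** The C9–C10 bond is cut. The seven-membered ring opens to a cyclopentene with two trans arms and the C10 stereocentre disappears. The forward step needs an enolate fixed at C9 under non-equilibrating conditions, face control at the acetyl carbonyl, and a precursor that is a single C7 epimer, since C7 cannot be corrected afterwards.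

**19 to 16.** The C8–C9 and C9–Br bonds are cut (one-carbon homologation of an acid). The forward sequence must stay neutral or acidic so that C7 and C1 do not epimerise.

**16 to 14 to 13.** The C8–N bond to the auxiliary is restored and the C10 carbonyl is traced back to an ethenyl group. The acetyl group is thereby masked through the Lewis-acidic and strongly basic steps. The forward oxidation must choose the monosubstituted alkene over the trisubstituted one, and the auxiliary cleavage must not touch C7.

**13 to 12 to 10.** The C4–C15 bond is cut, then the C4–O bond of the enol sulfonate back to a ketone. This returns to a cyclopentanone. The forward enolisation must be kinetic, toward C3.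

**10 to 8 and 5; 8 to 6 and 7.** The C6–C7 bond is cut, then the N–acyl bond. This is the only bond whose formation can set C7 under auxiliary control, because C6 is an unsubstituted acceptor carbon. The fragments are of similar size. The forward step needs face control on a Z-enolate; C5 is reset by protonation and must equilibrate to trans.

**5 to 3 to 1.** The C5=C6 bond goes back to a hydroxymethyl group, then the C5–C6 and C1–C10 bonds are cut. This reaches 1, a two-carbon ethenyl donor and a one-carbon electrophile. The forward step must deliver the ethenyl group enantioselectively to C1 and capture the enolate at C5 before proton exchange.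

## Other disconnections considered

Alternative 1: The cut is at C1–C5 and C9–C10, so both rings form together. The forward key step is a rhodium-catalysed intramolecular (5+2) cycloaddition of the tethered allene–vinylcyclopropane (3R,1E)-3-(tert-butyldimethylsilyloxy)-1-(1-isopropylcyclopropyl)octa-1,6,7-triene A1 to cis-fused 15-nor-4-(tert-butyldimethylsilyloxy)guaia-6,10(14)-diene A2.
- In its favour: two rings and two C–C bonds arise in one catalytic, atom-economical step from an acyclic precursor, and the silyloxy stereocentre should control the ring fusion. In ring-forming efficiency this alternative is better than the chosen plan.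
- Against it here: the fusion is cis and neither ring-fusion hydrogen is α to a carbonyl, so correction to trans needs a redox detour. C15 is missing. C8 is a plain methylene, and an allylic oxidation would have to tell it from C5 and C11. The C10 carbinol and the C7 centre would come from hydration and hydrogenation without an internal control element.
- Comparison: on structure it reaches the bicycle faster but at a lower oxidation level and with the wrong fusion. On mechanism the metallacycle pathway is at least as dependable as a medium-ring aldol. On step economy it is equal or better up to the bicycle and worse overall.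

Alternative 2: The cut is at C1–C5 and C6–C7, with a temporary C7–O–C10 bridge. The forward key step is a gold-catalysed cyclisation of the enyne ketone (10S,6E)-2,6,10-trimethyl-10-(triethylsilyloxy)dodec-6-en-11-yn-3-one A3 to the oxatricycle 7,10-epoxyguai-5-en-4-ol triethylsilyl ether A4. The alkyne is activated, the alkene attacks in a 5-exo-dig sense, the ketone oxygen captures C10 and a Prins-type closure forms C6–C7.
- In its favour: three bonds and three rings form at once, and C1 and C10 follow stereospecifically from the alkene geometry. On control of C10 this alternative is better than the chosen plan, which rests on a chelate preference. Step economy up to the tricycle is at least equal.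
- Against it here: the tertiary, allylic C7–O bond must be cleaved reductively to C7–H with defined configuration. C8 is an unactivated methylene and would need a C–H oxidation. The trans fusion depends on face-selective reduction of C5=C6. The C4 silyloxy group must be eliminated regioselectively toward C3.
- Comparison: structurally it overshoots (an extra bridge, no C8 oxygen), so the steps saved early are spent later on harder problems.

Alternative 3: The cut is at C6–C7 and C8–C9, with ring expansion. The forward key step is irradiation of cis-6-methylbicyclo[3.3.0]octa-3,6-dien-2-one A5 with 3-methylbut-1-ene A6 to give the head-to-tail cis-anti-cis cyclobutane ketone A7. Cleavage of C6–C9 would then open the seven-membered ring.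
- In its favour: a cheap alkene brings C7, C8 and the isopropyl group in one reagent-free step. Approach on the convex face sets C7 relative to C5 without an auxiliary, and on this point it is equal or better. After fragmentation C1 is α to the C10 ketone, so cis-to-trans correction is feasible.
- Against it here: a weakly polarised monoalkyl alkene usually gives poor head-to-head/head-to-tail control. The unactivated C6–C9 bond must cleave in preference to C8–C9. The outcome lacks C14 and the C8 oxygen, so C10 (by methyl addition) and C8 would be set without the 1,3-relay. A5 must itself be made enantioenriched.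
- Comparison: the mechanism is simple, but regiocontrol and the number of steps after the key step are worse than in the chosen plan.

Key step: step 10

Assumption: atom labels follow guaiane numbering throughout, and the (R)-BINAP rhodium catalyst is taken to add the ethenyl group to the enone face that corresponds to (R)-3-ethenylcyclopentanone, as it does with aryl and 1-alkenyl groups; (S)-BINAP is used if the sense proves opposite.

## Route

Step 1
Reactants: 1 cyclopent-2-en-1-one
Product: 3 (2R,3S)-3-ethenyl-2-(hydroxymethyl)cyclopentan-1-one, via zirconium enolate 2 (not isolated)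
Conditions: Cp2Zr(H)Cl, HC≡CH, THF, rt; [Rh(cod)(MeCN)2]BF4 (5 mol%), (R)-BINAP (6 mol%), 1, THF, rt; then CH2O (monomer in THF), −78 → 0 °C; aq. NH4Cl
Reagents that add atoms: acetylene C#C (transferred as Cp2Zr(Cl)CH=CH2, C=C[Zr](Cl)(C1C=CC=C1)C1C=CC=C1); formaldehyde C=O
Why: Rhodium-catalysed asymmetric 1,4-addition of an alkenylzirconocene with aldol capture of the enolate (three-component coupling); the BINAP-bound monovalent rhodium–ethenyl species adds to one face of 1 and sets C1, and the regiodefined zirconium enolate 2 takes up formaldehyde at C5 anti to the ethenyl group.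

Step 2
Reactants: 3 (2R,3S)-3-ethenyl-2-(hydroxymethyl)cyclopentan-1-one
Product: 5 (3S)-3-ethenyl-2-methylidenecyclopentan-1-one, via mesylate 4 (not isolated)
Conditions: MsCl, Et3N (3 equiv), CH2Cl2, 0 °C → rt
Reagents that add atoms: none
Why: Sulfonylation of the primary alcohol followed by E1cB elimination of the β-sulfonyloxy ketone; C1 is not α to the carbonyl and is untouched, and 5 is used at once in solution because 2-methylidene ketones dimerise.

Step 3
Reactants: 6 (4S)-4-benzyl-1,3-oxazolidin-2-one; 7 3-methylbutanoyl chloride
Product: 8 (4S)-4-benzyl-3-(3-methylbutanoyl)-1,3-oxazolidin-2-one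
Conditions: Et3N, DMAP (cat.), CH2Cl2, 0 °C → rt
Reagents that add atoms: none
Why: DMAP-catalysed N-acylation of the oxazolidinone by the acid chloride; no stereocentre is formed.

Step 4
Reactants: 8 (4S)-4-benzyl-3-(3-methylbutanoyl)-1,3-oxazolidin-2-one; 5 (3S)-3-ethenyl-2-methylidenecyclopentan-1-one
Product: 10 (4S)-4-benzyl-3-[(2S)-2-{[(1S,2S)-2-ethenyl-5-oxocyclopentyl]methyl}-3-methylbutanoyl]-1,3-oxazolidin-2-one, via chlorotitanium enolate 9 (not isolated)
Conditions: TiCl4, iPr2NEt, CH2Cl2, −78 → 0 °C; 5, 0 °C; aq. NH4Cl; then Et3N (cat.), CH2Cl2, rt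
Reagents that add atoms: none
Why: Michael addition of the chelated (Z)-chlorotitanium enolate of an N-acyloxazolidinone to an enone; the benzyl group shields one enolate face so that C6 adds to the other and C7 becomes S, while C5 arises by protonation of the ketone enolate and is equilibrated through the ketone to the more stable 1,5-trans isomer without enolising the hindered imide centre.

Step 5
Reactants: 10 (4S)-4-benzyl-3-[(2S)-2-{[(1S,2S)-2-ethenyl-5-oxocyclopentyl]methyl}-3-methylbutanoyl]-1,3-oxazolidin-2-one
Product: 12 (4S,5S)-5-{(2S)-2-[(4S)-4-benzyl-2-oxo-1,3-oxazolidine-3-carbonyl]-3-methylbutyl}-4-ethenylcyclopent-1-en-1-yl trifluoromethanesulfonate, via potassium enolate 11 (not isolated)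
Conditions: KN(SiMe3)2, THF, −78 °C; N-(5-chloropyridin-2-yl)bis(trifluoromethanesulfonimide), −78 °C
Reagents that add atoms: N-(5-chloropyridin-2-yl)bis(trifluoromethanesulfonimide) FC(F)(F)S(=O)(=O)N(c1ccc(Cl)cn1)S(=O)(=O)C(F)(F)F
Why: Kinetic deprotonation at the unhindered C3 methylene and O-sulfonylation of the enolate give the enol triflate with the double bond fixed at C3=C4; trapping at −78 °C should outrun enolate equilibration and attack on the imide, and C5 is no longer epimerisable afterwards.

Step 6
Reactants: 12 (4S,5S)-5-{(2S)-2-[(4S)-4-benzyl-2-oxo-1,3-oxazolidine-3-carbonyl]-3-methylbutyl}-4-ethenylcyclopent-1-en-1-yl trifluoromethanesulfonate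
Product: 13 (4S)-4-benzyl-3-[(2S)-2-{[(1S,5S)-5-ethenyl-2-methylcyclopent-2-en-1-yl]methyl}-3-methylbutanoyl]-1,3-oxazolidin-2-one
Conditions: MeMgCl, ZnCl2, THF, 0 °C; then 12, Pd(PPh3)4 (5 mol%), THF, rt → 50 °C
Reagents that add atoms: methylzinc chloride C[Zn]Cl
Why: Negishi coupling of an alkenyl triflate with methylzinc chloride at zerovalent palladium puts C15 on C4 with the alkene position fixed by the triflate; the imide is inert to the organozinc.

Step 7
Reactants: 13 (4S)-4-benzyl-3-[(2S)-2-{[(1S,5S)-5-ethenyl-2-methylcyclopent-2-en-1-yl]methyl}-3-methylbutanoyl]-1,3-oxazolidin-2-one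
Product: 14 (4S)-3-[(2S)-2-{[(1S,5R)-5-acetyl-2-methylcyclopent-2-en-1-yl]methyl}-3-methylbutanoyl]-4-benzyl-1,3-oxazolidin-2-one
Conditions: PdCl2 (10 mol%), CuCl (30 mol%), O2 (1 atm), DMF/H2O 7:1, rt
Reagents that add atoms: water O
Why: Wacker–Tsuji oxidation; divalent palladium hydroxypalladates the monosubstituted alkene in the Markovnikov sense and leaves the trisubstituted ring alkene alone, and the acid is not yet free so it cannot lactonise onto the ring alkene; C1, now α to the acetyl group, is already trans to the C5 arm.

Step 8
Reactants: 14 (4S)-3-[(2S)-2-{[(1S,5R)-5-acetyl-2-methylcyclopent-2-en-1-yl]methyl}-3-methylbutanoyl]-4-benzyl-1,3-oxazolidin-2-one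
Product: 16 (2S)-2-{[(1S,5R)-5-acetyl-2-methylcyclopent-2-en-1-yl]methyl}-3-methylbutanoic acid, via lithium peroxycarboxylate 15 (not isolated)
Conditions: LiOH, H2O2 (30%), THF/H2O 3:1, 0 °C; aq. Na2SO3; HCl to pH 2
Reagents that add atoms: hydrogen peroxide OO
Why: Hydroperoxide cleavage of the N-acyloxazolidinone at the exocyclic carbonyl, then reduction of the peracid; the weakly basic nucleophile does not enolise the hindered C7 centre and the auxiliary 6 is recovered.

Step 9
Reactants: 16 (2S)-2-{[(1S,5R)-5-acetyl-2-methylcyclopent-2-en-1-yl]methyl}-3-methylbutanoic acid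
Product: 19 (3S)-3-{[(1S,5R)-5-acetyl-2-methylcyclopent-2-en-1-yl]methyl}-1-bromo-4-methylpentan-2-one, via acid chloride 17 (not isolated), via diazoketone 18 (not isolated)
Conditions: (COCl)2, DMF (cat.), CH2Cl2, 0 °C → rt; Me3SiCHN2, MeCN/THF, 0 °C; HBr (1.1 equiv, 33% in AcOH), Et2O, −20 °C
Reagents that add atoms: (trimethylsilyl)diazomethane C[Si](C)(C)C=[N+]=[N-]; hydrogen bromide Br
Why: Acylation of a diazoalkane by the acid chloride and hydrobromination of the diazoketone (Nierenstein-type sequence) add C9 and bromine under neutral to acidic conditions that leave C7 and C1 alone; one equivalent of HBr at low temperature protonates the diazoketone before it can add to the ring alkene.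

Step 10
Reactants: 19 (3S)-3-{[(1S,5R)-5-acetyl-2-methylcyclopent-2-en-1-yl]methyl}-1-bromo-4-methylpentan-2-one
Product: 22 (1R,5S,7S,10R)-10-hydroxyguai-3-en-8-one, via samarium enolate 20 (not isolated), via samarium aldolate 21 (not isolated)
Conditions: SmI2 (2.5 equiv, 0.1 M in THF), THF, −78 °C, slow addition of 19 (final 0.01 M); pH 7 phosphate buffer at −78 °C
Reagents that add atoms: none
Why: SmI2 (divalent samarium) transfers two electrons to the C9–Br bond of 19 and gives the trivalent samarium enolate 20 with the double bond fixed at C8=C9; C9 then adds to the acetyl carbonyl C10 through a six-membered chelate in which samarium bridges O8 and O10, and the aldolate 21 is protonated cold so that it cannot revert. The closest known reaction type is the SmI2-promoted intramolecular Reformatsky (aldol) cyclisation of α-halo carbonyl compounds onto aldehydes and ketones, which is established for medium rings. The seven-membered ring closes in the 7-(enolendo)-exo-trig mode, because both enolate carbons C8 and C9 become ring atoms and the attacked carbonyl is exocyclic. The one new stereocentre, C10, is controlled by the trans arms on the cyclopentene together with the chelate: C9 can reach C10 only when it lies between C5 and H1 about the C1–C10 bond, and of the two carbonyl faces then open, the one that turns the metal-bound oxygen to the open H1 side and the small methyl group under the five-membered ring should be preferred, which gives the 10-hydroxyl cis to H1 (10R). The step needs regioselectivity (enolate at C9 and not at C7, C1 or C14), secured by the position of the bromine and by the low temperature that suppresses proton exchange; it needs chemoselectivity against ketyl formation, secured because dialkyl ketones are not reduced by SmI2 in THF at −78 °C without additives; and it needs retention at C7, secured because that centre is never part of the enolate. Slow addition at high dilution keeps intermolecular aldol addition and protonation of 20 by a second molecule of 19 low.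

Step 11
Reactants: 22 (1R,5S,7S,10R)-10-hydroxyguai-3-en-8-one
Product: 23 (1R,5S,7S,8R,10R)-guai-3-ene-8,10-diol
Conditions: Me4NBH(OAc)3 (5 equiv), MeCN/AcOH 1:1, −30 → −20 °C; aq. potassium sodium tartrate
Reagents that add atoms: none
Why: Saksena–Evans reduction; the C10 hydroxyl exchanges onto boron and hydride is delivered within the alkoxyborohydride to the C8 carbonyl face on the side of O10, so the new hydroxyl ends 1,3-anti (8R), and the acidic medium excludes retro-aldol cleavage.

Step 12
Reactants: 24 4-hydroxybenzoic acid
Product: 26 4-(tert-butyldimethylsilyloxy)benzoic acid, via bis-silyl derivative 25 (not isolated)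
Conditions: t-BuMe2SiCl (2.2 equiv), imidazole, DMF, rt; then AcOH/THF/H2O 3:1:1, rt
Reagents that add atoms: tert-butyldimethylsilyl chloride CC(C)(C)[Si](C)(C)Cl
Why: Silylation of phenol and acid followed by selective hydrolysis of the much more labile silyl ester leaves the phenol protected as its silyl ether.

Step 13
Reactants: 26 4-(tert-butyldimethylsilyloxy)benzoic acid; 23 (1R,5S,7S,8R,10R)-guai-3-ene-8,10-diol
Product: 28 (1R,5S,7S,8R,10R)-10-hydroxyguai-3-en-8-yl 4-(tert-butyldimethylsilyloxy)benzoate, via acid chloride 27 (not isolated)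
Conditions: 26, (COCl)2, DMF (cat.), CH2Cl2, 0 °C → rt; then 23, Et3N, DMAP, CH2Cl2, 0 °C → rt
Reagents that add atoms: none
Why: DMAP-catalysed acylation by the acid chloride takes the secondary C8 hydroxyl and leaves the tertiary C10 hydroxyl free; no stereocentre is touched.

Step 14
Reactants: 28 (1R,5S,7S,8R,10R)-10-hydroxyguai-3-en-8-yl 4-(tert-butyldimethylsilyloxy)benzoate
Product: 29 (1R,3R,4S,5S,7S,8R,10R)-3,4-epoxy-10-hydroxyguaian-8-yl 4-(tert-butyldimethylsilyloxy)benzoate
Conditions: VO(acac)2 (5 mol%), t-BuOOH (1.5 equiv, in decane), CH2Cl2, 0 °C → rt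
Reagents that add atoms: tert-butyl hydroperoxide CC(C)(C)OO
Why: Hydroxyl-directed vanadium-catalysed epoxidation; the vanadium alkyl peroxide bound to the bishomoallylic C10 oxygen delivers oxygen to the alkene face on the side of that hydroxyl (the H1 face), while C14 lies under the five-membered ring and hinders the other face, which sets 3R,4S; the syn epoxy alcohol cannot open itself by backside attack.

Step 15
Reactants: 29 (1R,3R,4S,5S,7S,8R,10R)-3,4-epoxy-10-hydroxyguaian-8-yl 4-(tert-butyldimethylsilyloxy)benzoate
Product: 30 (1R,3R,4S,5S,7S,8R,10R)-3,4-epoxy-10-hydroxyguaian-8-yl 4-hydroxybenzoate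
Conditions: Bu4NF (1.1 equiv), AcOH (1.1 equiv), THF, 0 °C
Reagents that add atoms: none
Why: Fluoride cleavage of the aryl silyl ether, buffered with acetic acid so that neither the ester nor the epoxide is attacked; no stereocentre is touched.

## Compound list

1 | cyclopent-2-en-1-one | O=C1C=CCC1 | starting material
2 | chlorobis(cyclopentadienyl)zirconium (3S)-3-ethenylcyclopent-1-en-1-olate | C=C[C@@H]1CCC(O[Zr](Cl)(C2C=CC=C2)C2C=CC=C2)=C1 | intermediate
3 | (2R,3S)-3-ethenyl-2-(hydroxymethyl)cyclopentan-1-one | OC[C@H]1[C@@H](CCC1=O)C=C | intermediate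
4 | [(1R,2S)-2-ethenyl-5-oxocyclopentyl]methyl methanesulfonate | CS(=O)(=O)OC[C@H]1[C@@H](CCC1=O)C=C | intermediate
5 | (3S)-3-ethenyl-2-methylidenecyclopentan-1-one | C=C1[C@@H](CCC1=O)C=C | intermediate
6 | (4S)-4-benzyl-1,3-oxazolidin-2-one | O=C1N[C@@H](Cc2ccccc2)CO1 | starting material
7 | 3-methylbutanoyl chloride | CC(C)CC(Cl)=O | starting material
8 | (4S)-4-benzyl-3-(3-methylbutanoyl)-1,3-oxazolidin-2-one | CC(C)CC(=O)N1[C@@H](Cc2ccccc2)COC1=O | intermediate
9 | trichlorotitanium (Z)-enolate of 8 | CC(C)/C=C(\O[Ti](Cl)(Cl)Cl)N1[C@@H](Cc2ccccc2)COC1=O | intermediate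
10 | (4S)-4-benzyl-3-[(2S)-2-{[(1S,2S)-2-ethenyl-5-oxocyclopentyl]methyl}-3-methylbutanoyl]-1,3-oxazolidin-2-one | CC(C)[C@H](C[C@H]1[C@@H](CCC1=O)C=C)C(=O)N1[C@@H](Cc2ccccc2)COC1=O | intermediate
11 | potassium (4S,5S)-5-{(2S)-2-[(4S)-4-benzyl-2-oxo-1,3-oxazolidine-3-carbonyl]-3-methylbutyl}-4-ethenylcyclopent-1-en-1-olate | CC(C)[C@H](C[C@H]1[C@@H](CC=C1[O-])C=C)C(=O)N1[C@@H](Cc2ccccc2)COC1=O.[K+] | intermediate
12 | (4S,5S)-5-{(2S)-2-[(4S)-4-benzyl-2-oxo-1,3-oxazolidine-3-carbonyl]-3-methylbutyl}-4-ethenylcyclopent-1-en-1-yl trifluoromethanesulfonate | CC(C)[C@H](C[C@H]1[C@@H](CC=C1OS(=O)(=O)C(F)(F)F)C=C)C(=O)N1[C@@H](Cc2ccccc2)COC1=O | intermediate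
13 | (4S)-4-benzyl-3-[(2S)-2-{[(1S,5S)-5-ethenyl-2-methylcyclopent-2-en-1-yl]methyl}-3-methylbutanoyl]-1,3-oxazolidin-2-one | CC(C)[C@H](C[C@H]1[C@@H](CC=C1C)C=C)C(=O)N1[C@@H](Cc2ccccc2)COC1=O | intermediate
14 | (4S)-3-[(2S)-2-{[(1S,5R)-5-acetyl-2-methylcyclopent-2-en-1-yl]methyl}-3-methylbutanoyl]-4-benzyl-1,3-oxazolidin-2-one | CC(C)[C@H](C[C@H]1[C@@H](CC=C1C)C(C)=O)C(=O)N1[C@@H](Cc2ccccc2)COC1=O | intermediate
15 | lithium (2S)-2-{[(1S,5R)-5-acetyl-2-methylcyclopent-2-en-1-yl]methyl}-3-methylbutaneperoxoate | CC(C)[C@H](C[C@H]1[C@@H](CC=C1C)C(C)=O)C(=O)O[O-].[Li+] | intermediate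
16 | (2S)-2-{[(1S,5R)-5-acetyl-2-methylcyclopent-2-en-1-yl]methyl}-3-methylbutanoic acid | CC(C)[C@H](C[C@H]1[C@@H](CC=C1C)C(C)=O)C(O)=O | intermediate
17 | (2S)-2-{[(1S,5R)-5-acetyl-2-methylcyclopent-2-en-1-yl]methyl}-3-methylbutanoyl chloride | CC(C)[C@H](C[C@H]1[C@@H](CC=C1C)C(C)=O)C(Cl)=O | intermediate
18 | (3S)-3-{[(1S,5R)-5-acetyl-2-methylcyclopent-2-en-1-yl]methyl}-1-diazo-4-methylpentan-2-one | CC(C)[C@H](C[C@H]1[C@@H](CC=C1C)C(C)=O)C(=O)C=[N+]=[N-] | intermediate
19 | (3S)-3-{[(1S,5R)-5-acetyl-2-methylcyclopent-2-en-1-yl]methyl}-1-bromo-4-methylpentan-2-one | CC(C)[C@H](C[C@H]1[C@@H](CC=C1C)C(C)=O)C(=O)CBr | intermediate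
20 | diiodosamarium C8=C9 enolate of 19 | CC(C)[C@H](C[C@H]1[C@@H](CC=C1C)C(C)=O)C(=C)O[Sm](I)I | intermediate
21 | diiodosamarium 10-alkoxide of (1R,5S,7S,10R)-10-hydroxyguai-3-en-8-one | CC(C)[C@@H]1C[C@H]2[C@@H](CC=C2C)[C@](C)(O[Sm](I)I)CC1=O | intermediate
22 | (1R,5S,7S,10R)-10-hydroxyguai-3-en-8-one | CC(C)[C@@H]1C[C@H]2[C@@H](CC=C2C)[C@](C)(O)CC1=O | intermediate
23 | (1R,5S,7S,8R,10R)-guai-3-ene-8,10-diol | CC(C)[C@@H]1C[C@H]2[C@@H](CC=C2C)[C@](C)(O)C[C@H]1O | intermediate
24 | 4-hydroxybenzoic acid | O=C(O)c1ccc(O)cc1 | starting material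
25 | tert-butyldimethylsilyl 4-(tert-butyldimethylsilyloxy)benzoate | CC(C)(C)[Si](C)(C)OC(=O)c1ccc(O[Si](C)(C)C(C)(C)C)cc1 | intermediate
26 | 4-(tert-butyldimethylsilyloxy)benzoic acid | CC(C)(C)[Si](C)(C)Oc1ccc(cc1)C(O)=O | intermediate
27 | 4-(tert-butyldimethylsilyloxy)benzoyl chloride | CC(C)(C)[Si](C)(C)Oc1ccc(cc1)C(Cl)=O | intermediate
28 | (1R,5S,7S,8R,10R)-10-hydroxyguai-3-en-8-yl 4-(tert-butyldimethylsilyloxy)benzoate | CC(C)[C@@H]1C[C@H]2[C@@H](CC=C2C)[C@](C)(O)C[C@H]1OC(=O)c1ccc(O[Si](C)(C)C(C)(C)C)cc1 | intermediate
29 | (1R,3R,4S,5S,7S,8R,10R)-3,4-epoxy-10-hydroxyguaian-8-yl 4-(tert-butyldimethylsilyloxy)benzoate | CC(C)[C@@H]1C[C@H]2[C@@H](C[C@H]3O[C@]32C)[C@](C)(O)C[C@H]1OC(=O)c1ccc(O[Si](C)(C)C(C)(C)C)cc1 | intermediate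
30 | (1R,3R,4S,5S,7S,8R,10R)-3,4-epoxy-10-hydroxyguaian-8-yl 4-hydroxybenzoate | CC(C)[C@@H]1C[C@H]2[C@@H](C[C@H]3O[C@]32C)[C@](C)(O)C[C@H]1OC(=O)c1ccc(O)cc1 | target

## Step count and least certain steps

Total step count: 15. Longest linear sequence: 13 steps from 1 (steps 1, 2, 4 to 11, 13 to 15); steps 3 and 12 prepare the side fragments 8 and 26.

**Step 10 (key step).** The most likely failures are protonation of the samarium enolate before the slower seven-membered closure onto a hindered ketone (giving simple reduction), proton exchange to the C7 enolate followed by five-membered aldol closure, and attack on the wrong face of the acetyl group. Fallback, from 19 back to 22: 19 is reduced with Zn and Me3SiCl in MeCN to the regiodefined silyl enol ether {[(3S)-3-{[(1S,5R)-5-acetyl-2-methylcyclopent-2-en-1-yl]methyl}-4-methylpent-1-en-2-yl]oxy}trimethylsilane F1. F1 is cyclised by Lewis-acid activation of the acetyl group (TiCl4, CH2Cl2, −78 °C; intramolecular Mukaiyama aldol). This route has no basic enolate, so proton exchange is excluded, and its open transition state offers the complementary face preference. Aqueous work-up gives 22.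

**Step 1.** Ethenyl transfer from zirconium to rhodium may be slower than for substituted alkenyl groups, so that enolate protonation or loss of enantioselectivity intervenes before capture. Fallback, from 1 back to 10: 1 is treated with CH2=CHMgBr and CuBr·SMe2 (cat.) in THF at −78 °C and the magnesium enolate is captured with formaldehyde. This gives 3 together with its enantiomer (2S,3R)-3-ethenyl-2-(hydroxymethyl)cyclopentan-1-one F2. Dehydration as in step 2 gives 5 together with (3R)-3-ethenyl-2-methylidenecyclopentan-1-one F3. Step 4 then gives 10 together with (4S)-4-benzyl-3-[(2S)-2-{[(1R,2R)-2-ethenyl-5-oxocyclopentyl]methyl}-3-methylbutanoyl]-1,3-oxazolidin-2-one F4, a diastereomer that is removed by chromatography or crystallisation. Enantioselection is thus replaced by resolution through the covalently bound auxiliary, at the cost of half the material.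

**Step 4.** Lewis-acid-induced oligomerisation of 5, or slow addition of the hindered 3-methylbutanoyl enolate, may lower conversion. Fallback, from 5 back to 10:
- Enamine catalysis: 3-methylbutanal adds to 5 with (S)-2-[diphenyl(trimethylsilyloxy)methyl]pyrrolidine (cat.) to give (2S)-2-{[(1S,2S)-2-ethenyl-5-oxocyclopentyl]methyl}-3-methylbutanal F5; the catalyst enantiomer is chosen to give 7S.
- Pinnick oxidation (NaClO2, NaH2PO4, 2-methylbut-2-ene) gives (2S)-2-{[(1S,2S)-2-ethenyl-5-oxocyclopentyl]methyl}-3-methylbutanoic acid F6.
- F6 is joined to 6 through the mixed anhydride (t-BuCOCl, Et3N, then 6 and LiCl) to give 10.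

**Step 11.** Exchange of the hindered tertiary hydroxyl onto boron may be slow, so that undirected reduction erodes the anti selectivity. Fallback, from 22 back to 28: Narasaka–Prasad reduction (Et2BOMe, NaBH4, THF/MeOH, −78 °C) gives the syn diol (1R,5S,7S,8S,10R)-guai-3-ene-8,10-diol F7. F7 is esterified with 26 under Mitsunobu conditions (PPh3, diisopropyl azodicarboxylate) with inversion at C8, giving 28 directly.

**Step 14.** Direction by a bishomoallylic tertiary hydroxyl may be too weak, giving slow reaction or poor facial selectivity. Fallback, from 23 back to 29: reagent-controlled Shi epoxidation of 23 (the fructose-derived ketone enantiomer matched to the H1 face, KHSO5, K2CO3, MeCN/H2O, 0 °C) gives (1R,3R,4S,5S,7S,8R,10R)-3,4-epoxyguaiane-8,10-diol F8. F8 is acylated at O8 with 27 (Et3N, DMAP) to give 29.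

## Further compounds

F1 | step 10 | {[(3S)-3-{[(1S,5R)-5-acetyl-2-methylcyclopent-2-en-1-yl]methyl}-4-methylpent-1-en-2-yl]oxy}trimethylsilane | CC(C)[C@H](C[C@H]1[C@@H](CC=C1C)C(C)=O)C(=C)O[Si](C)(C)C
F2 | step 1 | (2S,3R)-3-ethenyl-2-(hydroxymethyl)cyclopentan-1-one | OC[C@@H]1[C@H](CCC1=O)C=C
F3 | step 1 | (3R)-3-ethenyl-2-methylidenecyclopentan-1-one | C=C1[C@H](CCC1=O)C=C
F4 | step 1 | (4S)-4-benzyl-3-[(2S)-2-{[(1R,2R)-2-ethenyl-5-oxocyclopentyl]methyl}-3-methylbutanoyl]-1,3-oxazolidin-2-one | CC(C)[C@H](C[C@@H]1[C@H](CCC1=O)C=C)C(=O)N1[C@@H](Cc2ccccc2)COC1=O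
F5 | step 4 | (2S)-2-{[(1S,2S)-2-ethenyl-5-oxocyclopentyl]methyl}-3-methylbutanal | CC(C)[C@H](C[C@H]1[C@@H](CCC1=O)C=C)C=O
F6 | step 4 | (2S)-2-{[(1S,2S)-2-ethenyl-5-oxocyclopentyl]methyl}-3-methylbutanoic acid | CC(C)[C@H](C[C@H]1[C@@H](CCC1=O)C=C)C(O)=O
F7 | step 11 | (1R,5S,7S,8S,10R)-guai-3-ene-8,10-diol | CC(C)[C@@H]1C[C@H]2[C@@H](CC=C2C)[C@](C)(O)C[C@@H]1O
F8 | step 14 | (1R,3R,4S,5S,7S,8R,10R)-3,4-epoxyguaiane-8,10-diol | CC(C)[C@@H]1C[C@H]2[C@@H](C[C@H]3O[C@]32C)[C@](C)(O)C[C@H]1O
A1 | alternative 1 | (3R,1E)-3-(tert-butyldimethylsilyloxy)-1-(1-isopropylcyclopropyl)octa-1,6,7-triene | C=C=CCC[C@@H](O[Si](C)(C)C(C)(C)C)/C=C/C1(CC1)C(C)C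
A2 | alternative 1 | cis-fused 15-nor-4-(tert-butyldimethylsilyloxy)guaia-6,10(14)-diene | CC(C)C1=C[C@@H]2[C@@H](CC[C@H]2O[Si](C)(C)C(C)(C)C)C(=C)CC1
A3 | alternative 2 | (10S,6E)-2,6,10-trimethyl-10-(triethylsilyloxy)dodec-6-en-11-yn-3-one | CC(C)C(=O)CC/C(C)=C/CC[C@](C)(O[Si](CC)(CC)CC)C#C
A4 | alternative 2 | 7,10-epoxyguai-5-en-4-ol triethylsilyl ether | CC(C)[C@@]13C=C2[C@@H](CC[C@]2(C)O[Si](CC)(CC)CC)[C@](C)(O3)CC1
A5 | alternative 3 | cis-6-methylbicyclo[3.3.0]octa-3,6-dien-2-one | O=C1C=C[C@H]2[C@@H]1CC=C2C
A6 | alternative 3 | 3-methylbut-1-ene | CC(C)C=C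
A7 | alternative 3 | cis-anti-cis tricyclic cyclobutane ketone (head-to-tail photoadduct) | CC(C)[C@@H]1[C@H]3[C@H]2[C@H](CC=C2C)C(=O)[C@H]3C1
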